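**Retrosynthetic overview**

1. The target is epicatechin-(4β→8)-epicatechin 3-O-gallate-(4β→8)-epicatechin 3-O-gallate. It is traced to its octadecabenzyl ether 18, the two C4–C8 bonds to C4 cations from the 4β-(2-ethoxyethoxy) ether 13 (steps 9 and 11), and the two gallates to separate esterifications with acid 14, one on monomer 11 (step 8) and one on dimer 16 (step 10).
2. All three flavan units are the same protected flavan-3-ol 11, so one ring-forming sequence supplies the pyran ring of every unit, the middle one included.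
3. The pyran ring of 11 (O1–C2–C3–C4–C4a–C8a) is not closed as a six-membered ring. Its C3–OH comes from ketone 10, and 10 from the five-membered ring (O1–C2–C3–C3a–C7a) of 3-methylidene-2,3-dihydrobenzofuran 8 by an oxidative 1,2-aryl shift that inserts the exocyclic carbon between C3 and the aryl carbon.
4. Enabling feature: in each pyran ring the methylene C4 lies between the oxygen-bearing C3 and the aryl carbon C4a of the 5,7,8a-trioxygenated ring A. The ring is therefore a masked β-aryl ketone whose aryl carbon is an exceptional migrating group; the C3 carbonyl (an oxidation level above the target) is reduced again in step 6.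
5. Order of ring formation: aromatic rings are bought; the furan ring is closed by 5-exo-dig reductive Heck cyclization of aryl propargyl ether 7 (step 4), whose single stereocentre (the later C2) comes from a catalytic alkynylation and a Mitsunobu inversion; the pyran ring then arises by ring enlargement (step 5).

Key step: step 5

Remark: compounds 1, 3 and 14 are taken as purchasable benzyl ethers, and in step 2 the ProPhenol enantiomer is the one whose sense of induction gives 5.

**Route**

Step 1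
Reactants: 1 3,5-bis(benzyloxy)phenol
Product: 2 3,5-bis(benzyloxy)-2-iodophenol
Conditions: I2, NaHCO3, THF/H2O, 0 °C
Reagents that add atoms: iodine, [I][I]
Why: Electrophilic aromatic iodination of the phenoxide should go ortho to the free hydroxyl, because the position between the two benzyloxy groups is the more shielded one (a minor para isomer would be removed), and no stereocentre is formed.

Step 2
Reactants: 3 3,4-bis(benzyloxy)benzaldehyde; 4 ethynyltrimethylsilane
Product: 6 (R)-1-[3,4-bis(benzyloxy)phenyl]prop-2-yn-1-ol, via silyl alkynol 5 (not isolated)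
Conditions: Me2Zn, ProPhenol ligand (cat.), Ph3P=O (cat.), toluene, 0 °C; then K2CO3 (cat.), MeOH, rt
Reagents that add atoms: none
Why: Catalytic enantioselective alkynylation of an aldehyde by the alkynylzinc species formed from Me2Zn and bound to the chiral ProPhenol ligand sets the carbinol centre (the later C2 of every flavan unit) by catalyst control, and the basic methanolysis only cleaves the C–Si bond.

Step 3
Reactants: 2 3,5-bis(benzyloxy)-2-iodophenol; 6 (R)-1-[3,4-bis(benzyloxy)phenyl]prop-2-yn-1-ol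
Product: 7 (S)-1-[3,4-bis(benzyloxy)phenyl]prop-2-yn-1-yl 3,5-bis(benzyloxy)-2-iodophenyl ether
Conditions: PPh3, DIAD, toluene, 0 °C to rt
Reagents that add atoms: none
Why: Mitsunobu etherification, in which the acidic iodophenol displaces the activated propargylic oxygen in an SN2 step, so the carbinol centre is inverted from R to S.

Step 4
Reactants: 7 (S)-1-[3,4-bis(benzyloxy)phenyl]prop-2-yn-1-yl 3,5-bis(benzyloxy)-2-iodophenyl ether
Product: 8 (2R)-4,6-bis(benzyloxy)-2-[3,4-bis(benzyloxy)phenyl]-3-methylidene-2,3-dihydro-1-benzofuran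
Conditions: Pd(OAc)2 (cat.), PPh3, HCO2Na, DMF, 60 °C
Reagents that add atoms: none
Why: Reductive Heck cyclization, in which oxidative addition of zerovalent palladium into the C–I bond, 5-exo-dig syn-carbopalladation of the alkyne and formate reduction of the vinylpalladium close the furan ring and leave the exocyclic methylene, while the stereocentre is not touched.

Step 5
Reactants: 8 (2R)-4,6-bis(benzyloxy)-2-[3,4-bis(benzyloxy)phenyl]-3-methylidene-2,3-dihydro-1-benzofuran
Product: 10 (2R)-5,7-bis(benzyloxy)-2-[3,4-bis(benzyloxy)phenyl]chroman-3-one, via dimethyl ketal 9 (not isolated)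
Conditions: PhI(OH)OTs, MeOH, 0 °C; then 1 M HCl, THF, rt
Reagents that add atoms: methanol, CO (both methoxy groups of 9); water, O (carbonyl oxygen of 10)
Why: The electrophilic iodane adds to the CH2 terminus of the 1,1-disubstituted alkene and methanol captures the tertiary benzylic cation at C3; the C3a aryl carbon then shifts from C3 to the CH2 carbon (phenonium-like transition state) as iodobenzene leaves, and the methoxy-stabilised cation left at C3 is trapped as ketal 9 and hydrolysed to 10. The closest known reaction type is the hypervalent-iodine oxidative ring expansion of 1-methylidene benzocycloalkenes to β-aryl cycloalkanones (1,2-aryl shift, semipinacol-like). The six-membered ring is not closed by a cyclization but grows from the furan ring by insertion of the exocyclic carbon between C3 and the aryl carbon, a one-atom ring enlargement. No stereocentre is created: C3 becomes the carbonyl carbon, and C2, which takes part in no bond change, keeps its R configuration. The step needs aryl over alkyl (C2) migration, which would give the flavan-4-one, and alkene over arene attack by the iodane; the first is secured by the 2,4,6-trioxygenated ring A as the best migrating group present, the second by the exocyclic styrene-type alkene being the most nucleophilic site and by the low temperature. Capture of the cation by the solvent methanol should outrun loss of H-2, which would aromatise the furan ring.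

Step 6
Reactants: 10 (2R)-5,7-bis(benzyloxy)-2-[3,4-bis(benzyloxy)phenyl]chroman-3-one
Product: 11 5,7,3',4'-tetra-O-benzyl-(−)-epicatechin [(2R,3R)-5,7-bis(benzyloxy)-2-[3,4-bis(benzyloxy)phenyl]chroman-3-ol]
Conditions: Li[BH(s-Bu)3], LiBr, THF, −78 °C
Reagents that add atoms: none
Why: Hydride reduction of a cyclic ketone by a bulky borohydride from the face opposite the C2 aryl group should give the 2,3-cis alcohol (3R), a reduction with close precedent in flavan-3-one chemistry.

Step 7
Reactants: 11 5,7,3',4'-tetra-O-benzyl-(−)-epicatechin; 12 2-ethoxyethanol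
Product: 13 4β-(2-ethoxyethoxy)-5,7,3',4'-tetra-O-benzyl-(−)-epicatechin (2,3-cis and 3,4-trans; 2R,3R,4S)
Conditions: DDQ, CH2Cl2, rt
Reagents that add atoms: none
Why: Oxidative benzylic etherification, in which DDQ abstracts hydride from C4 (benzylic to ring A) and the alcohol adds to the quinone-methide-type cation from the face opposite the C2 aryl and C3 hydroxyl groups, which sets C4 as the 4β ether.

Step 8
Reactants: 11 5,7,3',4'-tetra-O-benzyl-(−)-epicatechin; 14 3,4,5-tris(benzyloxy)benzoic acid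
Product: 15 5,7,3',4'-tetra-O-benzyl-(−)-epicatechin 3-O-[3,4,5-tris(benzyloxy)benzoate]
Conditions: DCC, DMAP, CH2Cl2, rt
Reagents that add atoms: none
Why: Steglich (carbodiimide) esterification acylates the single free secondary hydroxyl at C3 without touching any stereocentre.

Step 9
Reactants: 13 4β-(2-ethoxyethoxy)-5,7,3',4'-tetra-O-benzyl-(−)-epicatechin; 15 5,7,3',4'-tetra-O-benzyl-(−)-epicatechin 3-O-[3,4,5-tris(benzyloxy)benzoate] (excess, recovered)
Product: 16 octa-O-benzyl procyanidin B2 3''-O-[3,4,5-tris(benzyloxy)benzoate] (tetra-O-benzylepicatechin-(4β→8)-tetra-O-benzylepicatechin 3-O-tri-O-benzylgallate; 3-OH of the upper unit free)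
Conditions: Me3SiOSO2CF3 (cat.), CH2Cl2, −78 °C
Reagents that add atoms: none
Why: Lewis-acid-promoted Friedel–Crafts-type flavan coupling, in which ionization of the C4 ether gives the ring-A-stabilised benzylic cation and the excess nucleophile attacks it through C8 from the face opposite the C2 aryl and C3 hydroxyl groups, so the new C4 stereocentre is 4β (3,4-trans).

Step 10
Reactants: 16 octa-O-benzyl procyanidin B2 3''-O-[3,4,5-tris(benzyloxy)benzoate]; 14 3,4,5-tris(benzyloxy)benzoic acid
Product: 17 octa-O-benzyl procyanidin B2 3,3''-bis-O-[3,4,5-tris(benzyloxy)benzoate]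
Conditions: DCC, DMAP, CH2Cl2, rt to 40 °C
Reagents that add atoms: none
Why: Steglich (carbodiimide) esterification acylates the one remaining free hydroxyl (C3 of the upper unit), the only free nucleophile, without touching any stereocentre.

Step 11
Reactants: 13 4β-(2-ethoxyethoxy)-5,7,3',4'-tetra-O-benzyl-(−)-epicatechin; 17 octa-O-benzyl procyanidin B2 3,3''-bis-O-[3,4,5-tris(benzyloxy)benzoate] (excess, recovered)
Product: 18 perbenzylated trimer (tetra-O-benzylepicatechin-(4β→8)-[tetra-O-benzylepicatechin 3-O-tri-O-benzylgallate]-(4β→8)-[tetra-O-benzylepicatechin 3-O-tri-O-benzylgallate]; 3-OH of the top unit free)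
Conditions: Me3SiOSO2CF3 (cat.), CH2Cl2, −78 °C
Reagents that add atoms: none
Why: The same Lewis-acid-promoted flavan coupling, in which the C4 cation from 13 should be taken by C8 of the upper unit of the dimer (its only free C8 and most nucleophilic free position) from the face opposite the C2 aryl and C3 hydroxyl groups, giving the second 4β→8 bond.

Step 12
Reactants: 18 perbenzylated trimer
Product: 19 (−)-epicatechin-(4β→8)-(−)-epicatechin 3-O-gallate-(4β→8)-(−)-epicatechin 3-O-gallate
Conditions: H2 (1 atm), Pd(OH)2/C, THF/MeOH/H2O, rt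
Reagents that add atoms: none
Why: Catalytic hydrogenolysis should cleave all eighteen benzyl ethers while the gallate esters and the C4–C8 bonds persist, and no stereocentre is affected.

**Compound list**

1 | 3,5-bis(benzyloxy)phenol | Oc1cc(OCc2ccccc2)cc(OCc2ccccc2)c1 | starting material
2 | 3,5-bis(benzyloxy)-2-iodophenol | Oc1cc(OCc2ccccc2)cc(OCc2ccccc2)c1I | intermediate
3 | 3,4-bis(benzyloxy)benzaldehyde | O=Cc1ccc(OCc2ccccc2)c(OCc2ccccc2)c1 | starting material
4 | ethynyltrimethylsilane | C#C[Si](C)(C)C | starting material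
5 | (S)-1-[3,4-bis(benzyloxy)phenyl]-3-(trimethylsilyl)prop-2-yn-1-ol | C[Si](C)(C)C#C[C@@H](O)c1ccc(OCc2ccccc2)c(OCc2ccccc2)c1 | intermediate
6 | (R)-1-[3,4-bis(benzyloxy)phenyl]prop-2-yn-1-ol | C#C[C@@H](O)c1ccc(OCc2ccccc2)c(OCc2ccccc2)c1 | intermediate
7 | (S)-1-[3,4-bis(benzyloxy)phenyl]prop-2-yn-1-yl 3,5-bis(benzyloxy)-2-iodophenyl ether | C#C[C@H](Oc1cc(OCc2ccccc2)cc(OCc2ccccc2)c1I)c1ccc(OCc2ccccc2)c(OCc2ccccc2)c1 | intermediate
8 | (2R)-4,6-bis(benzyloxy)-2-[3,4-bis(benzyloxy)phenyl]-3-methylidene-2,3-dihydro-1-benzofuran | C=C1c2c(OCc3ccccc3)cc(OCc3ccccc3)cc2O[C@@H]1c1ccc(OCc2ccccc2)c(OCc2ccccc2)c1 | intermediate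
9 | (2R)-5,7-bis(benzyloxy)-2-[3,4-bis(benzyloxy)phenyl]-3,3-dimethoxychromane | COC1(OC)Cc2c(OCc3ccccc3)cc(OCc3ccccc3)cc2O[C@@H]1c1ccc(OCc2ccccc2)c(OCc2ccccc2)c1 | intermediate
10 | (2R)-5,7-bis(benzyloxy)-2-[3,4-bis(benzyloxy)phenyl]chroman-3-one | O=C1Cc2c(OCc3ccccc3)cc(OCc3ccccc3)cc2O[C@@H]1c1ccc(OCc2ccccc2)c(OCc2ccccc2)c1 | intermediate
11 | 5,7,3',4'-tetra-O-benzyl-(−)-epicatechin [(2R,3R)-5,7-bis(benzyloxy)-2-[3,4-bis(benzyloxy)phenyl]chroman-3-ol] | O[C@@H]1Cc2c(OCc3ccccc3)cc(OCc3ccccc3)cc2O[C@@H]1c1ccc(OCc2ccccc2)c(OCc2ccccc2)c1 | intermediate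
12 | 2-ethoxyethanol | CCOCCO | starting material
13 | 4β-(2-ethoxyethoxy)-5,7,3',4'-tetra-O-benzyl-(−)-epicatechin (2,3-cis and 3,4-trans; 2R,3R,4S) | O[C@@H]1[C@@H](OCCOCC)c2c(OCc3ccccc3)cc(OCc3ccccc3)cc2O[C@@H]1c1ccc(OCc2ccccc2)c(OCc2ccccc2)c1 | intermediate
14 | 3,4,5-tris(benzyloxy)benzoic acid | OC(=O)c1cc(OCc2ccccc2)c(OCc2ccccc2)c(OCc2ccccc2)c1 | starting material
15 | 5,7,3',4'-tetra-O-benzyl-(−)-epicatechin 3-O-[3,4,5-tris(benzyloxy)benzoate] | O=C(O[C@@H]1Cc2c(OCc3ccccc3)cc(OCc3ccccc3)cc2O[C@@H]1c1ccc(OCc2ccccc2)c(OCc2ccccc2)c1)c1cc(OCc2ccccc2)c(OCc2ccccc2)c(OCc2ccccc2)c1 | intermediate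
16 | octa-O-benzyl procyanidin B2 3''-O-[3,4,5-tris(benzyloxy)benzoate] (3-OH of the upper unit free) | O[C@@H]1[C@@H](c2c(OCc5ccccc5)cc(OCc5ccccc5)c3c2O[C@H](c2ccc(OCc5ccccc5)c(OCc5ccccc5)c2)[C@H](OC(=O)c2cc(OCc5ccccc5)c(OCc5ccccc5)c(OCc5ccccc5)c2)C3)c2c(OCc5ccccc5)cc(OCc5ccccc5)cc2O[C@@H]1c1ccc(OCc5ccccc5)c(OCc5ccccc5)c1 | intermediate
17 | octa-O-benzyl procyanidin B2 3,3''-bis-O-[3,4,5-tris(benzyloxy)benzoate] | O=C(O[C@@H]1[C@@H](c2c(OCc5ccccc5)cc(OCc5ccccc5)c3c2O[C@H](c2ccc(OCc5ccccc5)c(OCc5ccccc5)c2)[C@H](OC(=O)c2cc(OCc5ccccc5)c(OCc5ccccc5)c(OCc5ccccc5)c2)C3)c2c(OCc5ccccc5)cc(OCc5ccccc5)cc2O[C@@H]1c1ccc(OCc5ccccc5)c(OCc5ccccc5)c1)c1cc(OCc5ccccc5)c(OCc5ccccc5)c(OCc5ccccc5)c1 | intermediate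
18 | perbenzylated trimer (tetra-O-benzylepicatechin-(4β→8)-[tetra-O-benzylepicatechin 3-O-tri-O-benzylgallate]-(4β→8)-[tetra-O-benzylepicatechin 3-O-tri-O-benzylgallate]; 3-OH of the top unit free) | O=C(O[C@@H]1[C@@H](c2c(OCc5ccccc5)cc(OCc5ccccc5)c3c2O[C@H](c2ccc(OCc5ccccc5)c(OCc5ccccc5)c2)[C@H](OC(=O)c2cc(OCc5ccccc5)c(OCc5ccccc5)c(OCc5ccccc5)c2)C3)c2c(OCc5ccccc5)cc(OCc5ccccc5)c([C@H]3c4c(OCc5ccccc5)cc(OCc5ccccc5)cc4O[C@H](c4ccc(OCc5ccccc5)c(OCc5ccccc5)c4)[C@@H]3O)c2O[C@@H]1c1ccc(OCc5ccccc5)c(OCc5ccccc5)c1)c1cc(OCc5ccccc5)c(OCc5ccccc5)c(OCc5ccccc5)c1 | intermediate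
19 | (−)-epicatechin-(4β→8)-(−)-epicatechin 3-O-gallate-(4β→8)-(−)-epicatechin 3-O-gallate | O=C(O[C@@H]1[C@@H](c2c(O)cc(O)c3c2O[C@H](c2ccc(O)c(O)c2)[C@H](OC(=O)c2cc(O)c(O)c(O)c2)C3)c2c(O)cc(O)c([C@H]3c4c(O)cc(O)cc4O[C@H](c4ccc(O)c(O)c4)[C@@H]3O)c2O[C@@H]1c1ccc(O)c(O)c1)c1cc(O)c(O)c(O)c1 | target

**Step count and risks**

Total step count: 12. Longest linear sequence: 10 steps (1 → 2 → 7 → 8 → 10 → 11 → 13 → 16 → 17 → 18 → 19; the branch from 3 is equally long).

Steps most likely to fail:

Step 5 (oxidative ring enlargement). The electrophilic iodane may attack the alkoxy-rich aromatic rings instead of the alkene, or the benzylic cation may lose H-2 so that the furan ring aromatises before the aryl shift. The fallback avoids hypervalent iodine and sets out from 8. Dihydroxylation (OsO4 cat., NMO, acetone/H2O) on the face away from the C2 aryl group should give (2R)-4,6-bis(benzyloxy)-2-[3,4-bis(benzyloxy)phenyl]-3-(hydroxymethyl)-2,3-dihydro-1-benzofuran-3-ol F1, with the tertiary hydroxyl trans to the aryl group. Sulfonylation of the primary hydroxyl (TsCl, pyridine, 0 °C) should give [(2R)-4,6-bis(benzyloxy)-2-[3,4-bis(benzyloxy)phenyl]-3-hydroxy-2,3-dihydro-1-benzofuran-3-yl]methyl 4-methylbenzenesulfonate F2. A pinacol-type rearrangement of this diol monosulfonate (LiClO4, CaCO3, THF, 50 °C), again with migration of the ring A carbon onto the CH2 group as the sulfonate leaves, should deliver ketone 10, where the route is rejoined.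

Step 4 (reductive Heck cyclization). A palladium hydride may move the exocyclic double bond into the ring, which aromatises 8 to the 3-methylbenzofuran, or the terminal alkyne may be consumed by palladium. The fallback sets out from 7 and replaces organopalladium chemistry by a radical chain (Bu3SnH, AIBN, benzene, 80 °C): the aryl radical from the C–I bond should close 5-exo-dig and the vinyl radical should take a hydrogen atom from the stannane to give 8 under neutral conditions. No compound outside the list arises (entry F0), and the route is rejoined at 8.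

Step 11 (second flavan coupling). Self-condensation of electrophile 13 through its own C8 may outrun attack by the hindered dimeric nucleophile 17, and substitution at a wrong ring position of 17 may occur. The fallback caps the electrophile and sets out from 11. Bromination (NBS, CH2Cl2, −78 °C) should give 8-bromo-5,7,3',4'-tetra-O-benzyl-(−)-epicatechin F3. Oxidative etherification (DDQ, 2-ethoxyethanol, CH2Cl2) should give 8-bromo-4β-(2-ethoxyethoxy)-5,7,3',4'-tetra-O-benzyl-(−)-epicatechin F4, which cannot oligomerise through C8 and can be used in excess. Coupling of F4 with 17 (Me3SiOSO2CF3, CH2Cl2, −78 °C) should give the perbenzylated trimer brominated at C8 of the top unit F5. Hydrogenolysis (H2, Pd(OH)2/C, Et3N, THF/MeOH/H2O) should remove the bromine together with the benzyl groups and give 19, where the route is rejoined.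

**Further compounds**

F1 | step 5 | (2R)-4,6-bis(benzyloxy)-2-[3,4-bis(benzyloxy)phenyl]-3-(hydroxymethyl)-2,3-dihydro-1-benzofuran-3-ol (tertiary OH trans to aryl) | OC[C@]1(O)c2c(OCc3ccccc3)cc(OCc3ccccc3)cc2O[C@@H]1c1ccc(OCc2ccccc2)c(OCc2ccccc2)c1
F2 | step 5 | [(2R)-4,6-bis(benzyloxy)-2-[3,4-bis(benzyloxy)phenyl]-3-hydroxy-2,3-dihydro-1-benzofuran-3-yl]methyl 4-methylbenzenesulfonate | Cc1ccc(cc1)S(=O)(=O)OC[C@]1(O)c2c(OCc3ccccc3)cc(OCc3ccccc3)cc2O[C@@H]1c1ccc(OCc2ccccc2)c(OCc2ccccc2)c1
F0 | step 4 | none | none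
F3 | step 11 | 8-bromo-5,7,3',4'-tetra-O-benzyl-(−)-epicatechin | O[C@@H]1Cc2c(OCc3ccccc3)cc(OCc3ccccc3)c(Br)c2O[C@@H]1c1ccc(OCc2ccccc2)c(OCc2ccccc2)c1
F4 | step 11 | 8-bromo-4β-(2-ethoxyethoxy)-5,7,3',4'-tetra-O-benzyl-(−)-epicatechin | O[C@@H]1[C@@H](OCCOCC)c2c(OCc3ccccc3)cc(OCc3ccccc3)c(Br)c2O[C@@H]1c1ccc(OCc2ccccc2)c(OCc2ccccc2)c1
F5 | step 11 | perbenzylated trimer 18 carrying bromine at C8 of the top unit | O=C(O[C@@H]1[C@@H](c2c(OCc5ccccc5)cc(OCc5ccccc5)c3c2O[C@H](c2ccc(OCc5ccccc5)c(OCc5ccccc5)c2)[C@H](OC(=O)c2cc(OCc5ccccc5)c(OCc5ccccc5)c(OCc5ccccc5)c2)C3)c2c(OCc5ccccc5)cc(OCc5ccccc5)c([C@H]3c4c(OCc5ccccc5)cc(OCc5ccccc5)c(Br)c4O[C@H](c4ccc(OCc5ccccc5)c(OCc5ccccc5)c4)[C@@H]3O)c2O[C@@H]1c1ccc(OCc5ccccc5)c(OCc5ccccc5)c1)c1cc(OCc5ccccc5)c(OCc5ccccc5)c(OCc5ccccc5)c1
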